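## Retrosynthetic overview

1. Target 16 ⇐ α-bromo ketone 15 (hydride reduction at C9) ⇐ spiro vinylogous ester 11, by γ-bromination at C10, conversion of the C7 carbonyl into the C7=C14 methylene and hydrolysis of the enol ether to the C9 ketone. Ring B is dimedone with all six ring carbons in place.
2. 11 ⇐ spiro diene 8: the ring A halogens come from the C2=C3 alkene by epoxidation, bromide opening at C2 and OH→Cl exchange at C3 with retention.
3. 8 ⇐ isoprene (C1–C4 and C15) + exocyclic enone 6, by a Diels–Alder reaction that forms C6–C1 and C5–C4 and closes ring A. The enabling feature: spiro atom C6 is α to C7 (the carbon that carries the exocyclic methylene, kept here at the ketone level) and C5 is its exocyclic neighbour. C5=C6–C7=O is therefore an s-cis-locked enone on ring B, and the rest of ring A (C1–C4 with C15 on C3) is exactly isoprene, its methyl para to C6.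
4. Ring order: ring B is bought (dimedone), ring A is closed in the key step. The one catalyst-controlled stereocentre, C6, then relays C2, C3, C10 and C9.

Key step: step 4

**Remarks**

- Numbering used throughout (spiro[5.5]undecane type): ring A = C1–C5, spiro atom C6, ring B = C7–C11; C14 = exocyclic methylene carbon on C7, C15 = methyl on C3. Names use these locants. The target is (2S,3S,6R,9S,10R); C6 is 6S in intermediates with a C7 carbonyl only because the CIP priorities of C7 and C11 change, not the geometry.
- Assumption: the sense of induction of the chiral acid in step 4 is not predicted here. The catalyst antipode that gives (6S)-8 is to be identified on the first run (both antipodes are equally accessible), and every later stereocentre follows from C6.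

## Route

Step 1
Reactants: 1 dimedone (5,5-dimethylcyclohexane-1,3-dione); 2 2-methylpropan-1-ol
Product: 3 3-(2-methylpropoxy)-5,5-dimethylcyclohex-2-en-1-one
Conditions: p-TsOH·H2O (cat.), toluene, reflux, Dean–Stark trap
Reagents that add atoms: none
Why: Acid-catalysed condensation of the symmetric 1,3-dione with the alcohol under azeotropic removal of water (vinylogous esterification) should give the vinylogous ester, in which the ring carbons already map onto C6–C11 of ring B.

Step 2
Reactants: 3 3-(2-methylpropoxy)-5,5-dimethylcyclohex-2-en-1-one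
Product: 4 6-[(dimethylamino)methyl]-3-(2-methylpropoxy)-5,5-dimethylcyclohex-2-en-1-one (racemic)
Conditions: LiN(i-Pr)2, THF, −78 °C; then Eschenmoser's salt, −78 °C to rt
Reagents that add atoms: Eschenmoser's salt (N,N-dimethylmethyleneiminium iodide), C=[N+](C)C.[I-]
Why: Kinetic deprotonation of a vinylogous ester takes place at the α′ CH2 (C6) and the lithium enolate should undergo a Mannich reaction with the preformed iminium salt; the new stereocentre is racemic and is removed in step 3.

Step 3
Reactants: 4 6-[(dimethylamino)methyl]-3-(2-methylpropoxy)-5,5-dimethylcyclohex-2-en-1-one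
Product: 6 3-(2-methylpropoxy)-5,5-dimethyl-6-methylidenecyclohex-2-en-1-one, via trimethylammonium iodide 5 (not isolated)
Conditions: MeI, Et2O, rt; then NaHCO3 (aq), CH2Cl2, rt
Reagents that add atoms: none
Why: N-Methylation turns the amine into a leaving group and mild base should trigger E1cB (Hofmann-type) elimination to the exocyclic enone, whose double bond cannot move into the ring because the neighbouring C11 is quaternary.

Step 4
Reactants: 6 3-(2-methylpropoxy)-5,5-dimethyl-6-methylidenecyclohex-2-en-1-one; 7 isoprene (2-methylbuta-1,3-diene)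
Product: 8 (6S)-9-(2-methylpropoxy)-3,11,11-trimethylspiro[5.5]undeca-2,8-dien-7-one
Conditions: isoprene (excess), confined chiral imidodiphosphorimidate Brønsted acid (from two 3,3′-diaryl-BINOL units, N-triflyl groups; 5 mol%), toluene, −40 °C
Reagents that add atoms: none
Why: The chiral acid activates the C7 carbonyl of the s-cis-locked exocyclic enone and isoprene adds across C5=C6 in a concerted, asynchronous [4+2] cycloaddition in which the C5–C4 bond leads and the C6–C1 bond, which creates the quaternary spiro centre next to CMe2, completes ring A. The closest known reaction type is the catalytic asymmetric spirocyclising Diels–Alder reaction of α-methylene cycloalkanones with simple 1,3-dienes under confined imidodiphosphorimidate acids, and in the racemic series the Lewis-acid Diels–Alder reaction of 3,3-dimethyl-2-methylenecyclohexanone with isoprene. Ring A is closed in a six-membered suprafacial [4π+2π] mode with the isoprene methyl para to C6, the normal orientation for a 2-substituted diene and an acid-activated enone. The only new stereocentre, C6, is set by the catalyst, whose chiral pocket should shield one face of the C5=C6 bond so that C1 is delivered to the face that gives the 6S adduct. The step needs face selectivity, para over meta regioselectivity, and chemoselectivity for the exocyclic alkene over the C8=C9 bond and over hetero-Diels–Alder dimerisation of the enone; the first is the task of the catalyst, the second follows from the diene methyl and the polarised enone, and the third is secured because C8=C9 is a deactivated β-alkoxy enone bond and the gem-dimethyl group next to C6 slows self-reaction. No later step needs an external source of chirality, since C2, C3, C10 and C9 are relayed from C6.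

Step 5
Reactants: 8 (6S)-9-(2-methylpropoxy)-3,11,11-trimethylspiro[5.5]undeca-2,8-dien-7-one
Product: 9 (2R,3S,6S)-2,3-epoxy-9-(2-methylpropoxy)-3,11,11-trimethylspiro[5.5]undec-8-en-7-one
Conditions: mCPBA, NaHCO3, CH2Cl2, 0 °C
Reagents that add atoms: mCPBA (3-chloroperoxybenzoic acid), OOC(=O)c1cccc(Cl)c1
Why: Prilezhaev epoxidation should be chemoselective for the electron-rich trisubstituted C2=C3 alkene over the push–pull C8=C9 bond, and the peracid should approach anti to the pseudo-axial C7 carbonyl arm at the spiro centre (the CMe2 arm prefers the pseudo-equatorial site, as with the angular methyl of a 2-ene steroid), which puts the oxygen on the face opposite to C7.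

Step 6
Reactants: 9 (2R,3S,6S)-2,3-epoxy-9-(2-methylpropoxy)-3,11,11-trimethylspiro[5.5]undec-8-en-7-one
Product: 10 (2S,3S,6S)-2-bromo-3-hydroxy-9-(2-methylpropoxy)-3,11,11-trimethylspiro[5.5]undec-8-en-7-one
Conditions: Li2NiBr4, THF, 0 °C to rt
Reagents that add atoms: dilithium tetrabromonickelate (Li2NiBr4), [Li+].[Li+].[Ni+2].[Br-].[Br-].[Br-].[Br-]
Why: SN2 opening of the trisubstituted epoxide by bromide at the secondary carbon C2 with inversion, in the trans-diaxial (Fürst–Plattner) mode, should place bromine on the face syn to C7 (2S) and leave the tertiary C3–O bond, and so the 3S carbinol, untouched.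

Step 7
Reactants: 10 (2S,3S,6S)-2-bromo-3-hydroxy-9-(2-methylpropoxy)-3,11,11-trimethylspiro[5.5]undec-8-en-7-one
Product: 11 (2S,3S,6S)-2-bromo-3-chloro-9-(2-methylpropoxy)-3,11,11-trimethylspiro[5.5]undec-8-en-7-one
Conditions: SOCl2, pyridine, CH2Cl2, −30 to 0 °C
Reagents that add atoms: thionyl chloride, O=S(Cl)Cl
Why: Ionisation of the tertiary chlorosulfite is assisted by the anti-periplanar C2 bromine (anchimeric assistance through a bromonium ion) and chloride should open the bridged ion at the tertiary carbon C3 anti to bromine, so that C–O is replaced by C–Cl with overall retention (double inversion) and the trans 2-bromo-3-chloro pattern of the target results.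

Step 8
Reactants: 11 (2S,3S,6S)-2-bromo-3-chloro-9-(2-methylpropoxy)-3,11,11-trimethylspiro[5.5]undec-8-en-7-one
Product: 13 (2S,3S,6S,10R)-2,10-dibromo-3-chloro-9-(2-methylpropoxy)-3,11,11-trimethylspiro[5.5]undec-8-en-7-one, via silyl dienol ether 12 (not isolated)
Conditions: LiN(i-Pr)2, Me3SiCl, THF, −78 °C; then NBS, NaHCO3, THF, −78 °C
Reagents that add atoms: N-bromosuccinimide, O=C1CCC(=O)N1Br
Why: With the α′ carbon (C6) quaternary, the amide base removes a γ-proton at C10 and O-silylation gives a 2-alkoxy-4-silyloxy diene that should take up bromine from NBS at its terminal carbon C10 (vinylogous Mukaiyama-type γ-halogenation); bromine is expected anti to the pseudo-axial C11 methyl, which is the face syn to C1 (10R) because the C1 methylene, the bulkier of the two ring A arms since it adjoins the C2 bromine, avoids the in-plane site next to the C7–OSi group and thereby fixes the twist of ring B.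

Step 9
Reactants: 13 (2S,3S,6S,10R)-2,10-dibromo-3-chloro-9-(2-methylpropoxy)-3,11,11-trimethylspiro[5.5]undec-8-en-7-one
Product: 15 (2S,3S,6R,10R)-2,10-dibromo-3-chloro-3,11,11-trimethyl-7-methylidenespiro[5.5]undecan-9-one, via dienol ether 14 (not isolated)
Conditions: Cp2Ti(μ-Cl)(μ-CH2)AlMe2, pyridine, THF–toluene, −40 to 0 °C; then oxalic acid, THF–H2O, 0 °C
Reagents that add atoms: Tebbe reagent Cp2Ti(μ-Cl)(μ-CH2)AlMe2, C[Al-]1(C)C[Ti](C2C=CC=C2)(C2C=CC=C2)[Cl+]1; water, O
Why: Tebbe methylenation should convert the ester-like, non-enolisable C7 carbonyl into the exocyclic methylene without base, and kinetic protonation of the resulting dienol ether at C8 followed by hydrolysis (as for steroidal dienol ethers) should unmask the C9 ketone as the β,γ-unsaturated isomer without touching C10.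

Step 10
Reactants: 15 (2S,3S,6R,10R)-2,10-dibromo-3-chloro-3,11,11-trimethyl-7-methylidenespiro[5.5]undecan-9-one
Product: 16 (2S,3S,6R,9S,10R)-2,10-dibromo-3-chloro-3,11,11-trimethyl-7-methylidenespiro[5.5]undecan-9-ol (target)
Conditions: i-Bu2AlH, CH2Cl2, −78 °C
Reagents that add atoms: none
Why: 1,2-Reduction of the α-bromo ketone by hydride anti to the C–Br bond (Cornforth/Felkin–Anh polar model, reinforced by the axial bromine) should give the cis-bromohydrin, that is the 9S alcohol, while halides and alkene survive at low temperature.

## Compound list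

1 | dimedone (5,5-dimethylcyclohexane-1,3-dione) | CC1(C)CC(=O)CC(=O)C1 | starting material
2 | 2-methylpropan-1-ol | CC(C)CO | starting material
3 | 3-(2-methylpropoxy)-5,5-dimethylcyclohex-2-en-1-one | CC(C)COC1=CC(=O)CC(C)(C)C1 | intermediate
4 | 6-[(dimethylamino)methyl]-3-(2-methylpropoxy)-5,5-dimethylcyclohex-2-en-1-one (racemic) | CC(C)COC1=CC(=O)C(CN(C)C)C(C)(C)C1 | intermediate
5 | {[6,6-dimethyl-4-(2-methylpropoxy)-2-oxocyclohex-3-en-1-yl]methyl}trimethylammonium iodide (racemic) | CC(C)COC1=CC(=O)C(C[N+](C)(C)C)C(C)(C)C1.[I-] | intermediate (not isolated)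
6 | 3-(2-methylpropoxy)-5,5-dimethyl-6-methylidenecyclohex-2-en-1-one | CC(C)COC1=CC(=O)C(=C)C(C)(C)C1 | intermediate
7 | isoprene (2-methylbuta-1,3-diene) | C=CC(C)=C | starting material
8 | (6S)-9-(2-methylpropoxy)-3,11,11-trimethylspiro[5.5]undeca-2,8-dien-7-one | O=C1C=C(OCC(C)C)CC(C)(C)[C@@]12CCC(C)=CC2 | intermediate
9 | (2R,3S,6S)-2,3-epoxy-9-(2-methylpropoxy)-3,11,11-trimethylspiro[5.5]undec-8-en-7-one (epoxide anti to C7) | O=C1C=C(OCC(C)C)CC(C)(C)[C@@]12CC[C@]3(C)O[C@@H]3C2 | intermediate
10 | (2S,3S,6S)-2-bromo-3-hydroxy-9-(2-methylpropoxy)-3,11,11-trimethylspiro[5.5]undec-8-en-7-one | O=C1C=C(OCC(C)C)CC(C)(C)[C@@]12CC[C@](C)(O)[C@@H](Br)C2 | intermediate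
11 | (2S,3S,6S)-2-bromo-3-chloro-9-(2-methylpropoxy)-3,11,11-trimethylspiro[5.5]undec-8-en-7-one | O=C1C=C(OCC(C)C)CC(C)(C)[C@@]12CC[C@](C)(Cl)[C@@H](Br)C2 | intermediate
12 | (2S,3S,6S)-2-bromo-3-chloro-9-(2-methylpropoxy)-3,11,11-trimethyl-7-(trimethylsilyloxy)spiro[5.5]undeca-7,9-diene | C[Si](C)(C)OC1=CC(OCC(C)C)=CC(C)(C)[C@@]12CC[C@](C)(Cl)[C@@H](Br)C2 | intermediate (not isolated)
13 | (2S,3S,6S,10R)-2,10-dibromo-3-chloro-9-(2-methylpropoxy)-3,11,11-trimethylspiro[5.5]undec-8-en-7-one | O=C1C=C(OCC(C)C)[C@H](Br)C(C)(C)[C@@]12CC[C@](C)(Cl)[C@@H](Br)C2 | intermediate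
14 | (2S,3S,6R,10R)-2,10-dibromo-3-chloro-9-(2-methylpropoxy)-3,11,11-trimethyl-7-methylidenespiro[5.5]undec-8-ene | C=C1C=C(OCC(C)C)[C@H](Br)C(C)(C)[C@@]12CC[C@](C)(Cl)[C@@H](Br)C2 | intermediate (not isolated)
15 | (2S,3S,6R,10R)-2,10-dibromo-3-chloro-3,11,11-trimethyl-7-methylidenespiro[5.5]undecan-9-one | C=C1CC(=O)[C@H](Br)C(C)(C)[C@@]12CC[C@](C)(Cl)[C@@H](Br)C2 | intermediate
16 | (2S,3S,6R,9S,10R)-2,10-dibromo-3-chloro-3,11,11-trimethyl-7-methylidenespiro[5.5]undecan-9-ol | C=C1C[C@H](O)[C@H](Br)C(C)(C)[C@@]12CC[C@](C)(Cl)[C@@H](Br)C2 | target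

## Step count and risks

Total step count: 10. Longest linear sequence: 10 steps (from dimedone).

**Step 8.** What may go wrong: bromine transfer to C10 with poor facial selectivity, since the face syn to C1 also carries a 1,3-related CH2 group, or loss of the C10 configuration by enolisation on the way to 15. Fallback: the relay is replaced by catalyst control. Starting again from 11, steps 8 and 9 are run without regard to the C10 configuration. This gives 13 together with its 10-epimer, (2S,3S,6S,10S)-2,10-dibromo-3-chloro-9-(2-methylpropoxy)-3,11,11-trimethylspiro[5.5]undec-8-en-7-one F1, and then 15 together with its 10-epimer, (2S,3S,6R,10S)-2,10-dibromo-3-chloro-3,11,11-trimethyl-7-methylidenespiro[5.5]undecan-9-one F2. The mixture is reduced by asymmetric transfer hydrogenation under dynamic kinetic resolution (RuCl(p-cymene)[(S,S)-TsDPEN] or its antipode, whichever gives the 9S carbinol; HCO2H–Et3N 5:2, CH2Cl2, 0 °C). The α-bromo ketone epimers interconvert through the enol, only the 10R ketone should fit the catalyst, and hydride is delivered anti to bromine, so both epimers should funnel into cis-bromohydrin 16, where the route is rejoined.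

**Step 9.** What may go wrong: no reaction of the titanium methylidene at the C7 carbonyl, which is flanked by the spiro centre, the C11 methyl groups and the C2 bromine, or migration of the exocyclic alkene into conjugation during hydrolysis. Fallback: the carbon is brought in by the smallest available nucleophile and the alkene is made in a separate elimination. From 13, MeLi/CeCl3 (THF, −78 °C) should give the tertiary allylic alcohol (2S,3S,6S,10R)-2,10-dibromo-3-chloro-9-(2-methylpropoxy)-3,7,11,11-tetramethylspiro[5.5]undec-8-en-7-ol F3 (the C7 configuration is of no consequence). Burgess reagent (benzene, rt) dehydrates it, and because C14 carries the only β-hydrogens the product can only be dienol ether 14. There the route is rejoined for the oxalic acid hydrolysis to 15.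

**Step 4.** What may go wrong: slow turnover of the acid catalyst with the Lewis-basic vinylogous ester (strong binding, weak activation) and, with it, poor face or para/meta selectivity. Fallback: the spiro centre is set by palladium-catalysed enantioselective decarboxylative allylic alkylation and ring A is closed by olefin metathesis. From 3, alkylation at C6 (LiN(i-Pr)2; 4-iodo-2-methylbut-1-ene) gives racemic 3-(2-methylpropoxy)-5,5-dimethyl-6-(3-methylbut-3-en-1-yl)cyclohex-2-en-1-one F4. O-Acylation of its enolate with allyl chloroformate gives allyl 3,3-dimethyl-2-(3-methylbut-3-en-1-yl)-5-(2-methylpropoxy)cyclohexa-1,5-dien-1-yl carbonate F5. Pd2(dba)3 with (R)-t-Bu-PHOX (or its antipode, whichever gives the 6S centre) expels CO2 and should deliver (6S)-3-(2-methylpropoxy)-5,5-dimethyl-6-(3-methylbut-3-en-1-yl)-6-(prop-2-en-1-yl)cyclohex-2-en-1-one F6. Ring-closing metathesis with the second-generation Grubbs catalyst joins the two terminal alkenes to the C2=C3 bond with loss of ethene and gives 8, where the route is rejoined.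

## Further compounds

F1 | step 8 | (2S,3S,6S,10S)-2,10-dibromo-3-chloro-9-(2-methylpropoxy)-3,11,11-trimethylspiro[5.5]undec-8-en-7-one | O=C1C=C(OCC(C)C)[C@@H](Br)C(C)(C)[C@@]12CC[C@](C)(Cl)[C@@H](Br)C2
F2 | step 8 | (2S,3S,6R,10S)-2,10-dibromo-3-chloro-3,11,11-trimethyl-7-methylidenespiro[5.5]undecan-9-one | C=C1CC(=O)[C@@H](Br)C(C)(C)[C@@]12CC[C@](C)(Cl)[C@@H](Br)C2
F3 | step 9 | (2S,3S,6S,10R)-2,10-dibromo-3-chloro-9-(2-methylpropoxy)-3,7,11,11-tetramethylspiro[5.5]undec-8-en-7-ol (C7 epimers) | CC1(O)C=C(OCC(C)C)[C@H](Br)C(C)(C)[C@@]12CC[C@](C)(Cl)[C@@H](Br)C2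
F4 | step 4 | 3-(2-methylpropoxy)-5,5-dimethyl-6-(3-methylbut-3-en-1-yl)cyclohex-2-en-1-one (racemic) | CC(C)COC1=CC(=O)C(CCC(C)=C)C(C)(C)C1
F5 | step 4 | allyl 3,3-dimethyl-2-(3-methylbut-3-en-1-yl)-5-(2-methylpropoxy)cyclohexa-1,5-dien-1-yl carbonate | C=CCOC(=O)OC1=C(CCC(C)=C)C(C)(C)CC(OCC(C)C)=C1
F6 | step 4 | (6S)-3-(2-methylpropoxy)-5,5-dimethyl-6-(3-methylbut-3-en-1-yl)-6-(prop-2-en-1-yl)cyclohex-2-en-1-one | O=C1C=C(OCC(C)C)CC(C)(C)[C@@]1(CC=C)CCC(C)=C
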